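The numbers of this flask are those of an exercise; the rest is arithmetic.

Slowness runs this flask: the solid substrate dissolves slowly, and the dissolved substrate joins the reagent slowly and reversibly.

solid substrate 0.25 M; reagent 1.00 equiv; protic impurity 5.00 mM; time 4.0 min

    solid substrate ⇌ dissolved substrate, rate k1*(cs1 - [dissolved substrate]) while solid is left; crystals form when [dissolved substrate] > cs1 (cs1 = 0.16 M, k1 = 0.0077 /s)
    dissolved substrate + reagent ⇌ target (K2 = 3.0 /M, k2 = 0.028 /M/s)
    dissolved substrate + target → side product (k3 = 0.0044 /M/s)
    solid substrate + protic impurity → quenched substrate (k4 = 0.48 /M/s)

- Saturday's: doubling the solubility in step 1, all else as stated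
- Sunday's: doubling the amount of reagent, all else as stated
- Wednesday's: doubling the dissolution coefficient of step 1, all else as stated

- percentages count the solid substrate that a species holds: one side product counts as two
- solid, in amounts per volume of the solution: solid substrate
- at the start none of the solid substrate is in solution
- run time (flask): 4.0 min

- amount of target at 4.0 min, in percent of the solid substrate charged
- the change that raises the amount of target at 4.0 min, in percent of the solid substrate charged most ("none" if none brings more than 2 percentage points) (Saturday's / Sunday's / Wednesday's / none)
- amount of target at 4.0 min, in percent of the solid substrate charged, after Saturday's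

**Bound share.** I took step 2 at equilibrium with the solution held at its solubility. Then [target]/[reagent] is 3.0 /M times 0.16 M, or 0.480. So the bound share, the part of the reagent held as target at that rest, is 32.4%. At 1.00 equiv this is also my ceiling for y, and the charge covers it: solution and target need 0.241 M of 0.25 M.

**Reading it.** Wednesday's leaves the share unchanged, since the dissolution coefficient isn't in it. Saturday's asks for more than the charge, and so does Sunday's. I therefore reckoned those two with the substrate wholly in solution, giving ceilings of 33.3% and 52.5%. I chose Sunday's, whose ceiling is higher than the others.

**One number?** No. The dissolving half-time of 1.50 min and the forward half-life of 1.7 min add up to 3.15 min of the 4.0 min, so I expected y well below its ceiling.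

**Forecast.** It gave 19.6%, Sunday's and 30.5%: “Sunday's edges it, though the margin is modest”.

**Result.** The simulation gave 19.4%, Sunday's and 28.9%, so the forecast stands. Sunday's gained 14 percentage points, Saturday's 9.5 points and Wednesday's 5.3 points.

**Falling short.** The forecast's y would fail with the reagent moved to 0.710 equiv or 1.32 equiv, where y shifts by 5 points. The flask reached 59.8% of its bound share, held down in part by the reverse step and the low solubility together: from 19.4%, removing the reverse step gave 33.4%. The neighbour flask at 0.600 equiv has a ceiling of 19.4%, and the same fraction of it predicts 11.6%; that flask gave 12.4%.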